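**Strategy.** The enone decalin is cut through ring B at C6–C7 (acyl bond of the C7 ketone) and at C9–C10 (enone β-carbon to the quaternary ring-fusion carbon). One flask operation makes both bonds: the alkyllithium from ring-A iodide 19 is acylated by Weinreb enamide 13, which already carries the sclareolide-derived trans-decalin half, and an iron hydride then converts the exocyclic C10=CH2 group into the methyl-bearing C10 radical, which closes 6-endo onto C9. The step exploits the angular methyl on quaternary C10 of the cis-fused ring A/B junction and the C7(=O)–C8=C9 enone of ring B. The precursor is an open dienone made in the flask.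

Key step: step 14

Remark on numbering: the enone half is numbered like a terpenoid decalin (C3 carbinol, C4 gem-dimethyl, C5/C10 ring fusion, C7 ketone, C8=C9). The saturated half carries primed numbers, and the two CH2 groups between C9 and C9′ are C12′ and C11′.

Remark on stereochemistry (read from the SMILES): the saturated half is the usual trans-decalin of the sclareolide series (3β-OH, 5α-H, 8α-CH3, 9β side chain, 10β-CH3). The enone half is cis-fused, with C3–OH, C5–H and C10–CH3 on one face, so C6 on C5 is trans to the C3 oxygen.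

Remark on supply: 1, 10 and 14 are taken as commercial.

Step 1
Reactants: 1 (+)-sclareolide
Product: 2 3β-hydroxysclareolide
Conditions: cytochrome P450 monooxygenase (engineered P450 BM3 variant, cell lysate), NADP+ (cat.), Na2HPO3, phosphite dehydrogenase, air, phosphate buffer pH 8, 25 °C
Reagents that add atoms: dioxygen, O=O
Why: Enzymatic C–H hydroxylation by oxygen rebound with retention oxidises the equatorial C3–H of ring A and sets the 3β (3S) alcohol, a site selectivity on this lactone that no small reagent offers.

Step 2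
Reactants: 2 3β-hydroxysclareolide
Product: 3 3β-(tert-butyldimethylsilyloxy)sclareolide
Conditions: TBSOTf, 2,6-lutidine, CH2Cl2, 0 °C
Reagents that add atoms: tert-butyldimethylsilyl triflate, CC(C)(C)[Si](C)(C)OS(=O)(=O)C(F)(F)F
Why: Silyl triflate silylation protects the hindered secondary alcohol before the dehydration and the organometallic steps and leaves the lactone untouched.

Step 3
Reactants: 3 silylated lactone
Product: 5 3β-(tert-butyldimethylsilyloxy)-N-methoxy-N-methyl-13,14,15,16-tetranorlabd-8(17)-en-12-amide, via hydroxy Weinreb amide 4 (not isolated)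
Conditions: MeNH(OMe)·HCl, AlMe3, CH2Cl2, 0 to 25 °C; aqueous tartrate work-up, crude 4 taken on; then SOCl2, pyridine, CH2Cl2, −78 °C
Reagents that add atoms: N,O-dimethylhydroxylamine hydrochloride, CNOC.Cl
Why: Aluminium amide opening of the lactone (Weinreb amide synthesis) gives tertiary alcohol 4, which is dehydrated crude because it relactonises readily; its equatorial C8–O chlorosulfite has no antiperiplanar ring hydrogen, so the pyridine-mediated E2 elimination should take a methyl hydrogen and give the single exocyclic alkene with C9 untouched.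

Step 4
Reactants: 5 exocyclic alkene Weinreb amide
Product: 6 3β-(tert-butyldimethylsilyloxy)-N-methoxy-N-methyl-8βH-13,14,15,16-tetranorlabdan-12-amide (8α-methyl)
Conditions: Mn(dpm)3 (cat.), PhSiH3, t-BuOOH, i-PrOH, 22 °C
Reagents that add atoms: none
Why: Mukaiyama-type hydrogen-atom-transfer hydrogenation gives the tertiary C8 radical, which should take its hydrogen under thermodynamic control so that the methyl ends equatorial (8α, trans to the C9 chain), where catalytic hydrogenation would favour the axial methyl.

Step 5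
Reactants: 6 saturated Weinreb amide
Product: 8 3β-(tert-butyldimethylsilyloxy)-8βH-13,14,15,16-tetranorlabdan-12-ol, via aldehyde 7 (not isolated)
Conditions: i-Bu2AlH, THF, −78 °C; then MeOH, NaBH4, 0 °C
Reagents that add atoms: none
Why: Hydride reduction of the Weinreb amide stops at the chelated hemiaminal, which releases aldehyde 7 on methanol quench, and borohydride reduces it in the same flask to the primary alcohol without touching a stereocentre.

Step 6
Reactants: 8 primary alcohol
Product: 9 12-iodo-3β-(tert-butyldimethylsilyloxy)-8βH-13,14,15,16-tetranorlabdane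
Conditions: I2, PPh3, imidazole, CH2Cl2, 0 to 25 °C
Reagents that add atoms: iodine, II
Why: Appel-type iodination substitutes the unhindered primary alcohol by SN2.

Step 7
Reactants: 10 (E)-3-iodo-2-methylprop-2-enoic acid
Product: 11 (E)-3-iodo-N-methoxy-N,2-dimethylprop-2-enamide
Conditions: 1,1'-carbonyldiimidazole, CH2Cl2, 25 °C; then MeNH(OMe)·HCl
Reagents that add atoms: N,O-dimethylhydroxylamine hydrochloride, CNOC.Cl
Why: Amide formation through the acyl imidazole leaves the E vinyl iodide unchanged.

Step 8
Reactants: 9 primary iodide and 11 iodo Weinreb amide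
Product: 13 (2E)-N-methoxy-N,2-dimethylpent-2-enamide carrying at C5 the C9′ decalin unit of 9 (C4 = C12′; C5 = C11′), via alkylzinc iodide 12 (not isolated)
Conditions: Zn dust, LiCl, THF, 45 °C; then 11, Pd(PPh3)4 (5 mol %), THF, 25 °C
Reagents that add atoms: none
Why: Negishi sp3–sp2 coupling joins C12′ to the vinyl carbon (the later C9) with retention of the E geometry.

Step 9
Reactants: 14 neryl acetate
Product: 15 (2Z)-5-[(2S)-3,3-dimethyloxiran-2-yl]-3-methylpent-2-en-1-yl acetate ((S)-6,7-epoxyneryl acetate)
Conditions: enantiomer of the fructose-derived Shi ketone (30 mol %), KHSO5 (as Oxone), K2CO3, Bu4NHSO4, MeCN–dimethoxymethane–aq. buffer, 0 °C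
Reagents that add atoms: potassium peroxymonosulfate, [K+].[O-]S(=O)(=O)OO
Why: Shi epoxidation attacks the electron-rich remote trisubstituted olefin rather than the olefin deactivated by the allylic acetate, and the L-series ketone sets the S epoxide that becomes C3.

Step 10
Reactants: 15 (S)-6,7-epoxyneryl acetate
Product: 16 [(1S,3S)-3-hydroxy-2,2-dimethyl-6-methylidenecyclohexyl]methyl acetate (OH and CH2OAc trans)
Conditions: Cp2TiCl2 (20 mol %), Mn dust, Me3SiCl, 2,4,6-collidine, THF, 25 °C; then dilute aq. HCl
Reagents that add atoms: none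
Why: Nugent–RajanBabu-type opening of the epoxide by Cp2TiCl (trivalent titanium) gives the tertiary C4 radical, which closes 6-endo through a chair with the C3–O bond equatorial; the Z olefin forces the CH2OAc group on C5 axial (Stork–Eschenmoser-type transfer of olefin geometry), hence trans to the C3 oxygen, and trapping of the C10 radical by titanium with β-hydride elimination leaves the exocyclic methylene.

Step 11
Reactants: 16 trans hydroxy acetate
Product: 17 [(1S,3S)-3-(tert-butyldimethylsilyloxy)-2,2-dimethyl-6-methylidenecyclohexyl]methyl acetate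
Conditions: TBSOTf, 2,6-lutidine, CH2Cl2, 0 °C
Reagents that add atoms: tert-butyldimethylsilyl triflate, CC(C)(C)[Si](C)(C)OS(=O)(=O)C(F)(F)F
Why: Silylation protects the C3 alcohol before the organolithium step.

Step 12
Reactants: 17 silyl ether acetate
Product: 18 [(1S,3S)-3-(tert-butyldimethylsilyloxy)-2,2-dimethyl-6-methylidenecyclohexyl]methanol
Conditions: K2CO3 (cat.), MeOH, 25 °C
Reagents that add atoms: none
Why: Transesterification removes the primary acetate and leaves the silyl ether.

Step 13
Reactants: 18 primary alcohol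
Product: 19 the iodide of 18 ((1S,3S)-configured iodomethyl compound, C6–I)
Conditions: I2, PPh3, imidazole, CH2Cl2, 0 to 25 °C
Reagents that add atoms: iodine, II
Why: Appel-type iodination at the primary carbon; C5 is not touched.

Step 14
Reactants: 19 ring-A iodide and 13 Weinreb enamide
Product: 22 bis-silylated cis-fused 8,9-dihydro ketone (C7 ketone; C9–H on the face of C10–CH3; C8–CH3 equatorial), via alkyllithium 20 (not isolated), via dienone 21 (not isolated)
Conditions: 19, t-BuLi (2.1 equiv), Et2O–pentane, −78 °C; then 13, THF, −78 to 0 °C; then AcOH, solvent exchange to EtOH–ethylene glycol in the same flask; then Fe(acac)3 (0.5 equiv), PhSiH3 (3 equiv), 60 °C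
Reagents that add atoms: none
Why: Iodine–lithium exchange gives alkyllithium 20, which adds once to the Weinreb amide of 13 (chelated adduct, no over-addition) and forms C6–C7; acid releases dienone 21, and Fe(acac)3/PhSiH3 then transfers a hydrogen atom to the CH2 terminus of the exocyclic C10=CH2 bond, creating the angular methyl and the tertiary C10 radical, which adds to C9 of the enone before the α-keto radical is reduced and protonated. The closest known types are the Weinreb ketone synthesis and the iron-hydride (Mukaiyama-type HAT) reductive olefin–enone Giese cyclization. Ring B closes in the 6-endo-trig mode; the 5-exo mode is disfavoured by the C8 methyl and by the polarity match of the nucleophilic radical with the enone β-carbon. C10 is controlled by the C5 stereocentre: allylic strain with the C10 substituent and the C4 gem-dimethyl group holds the C5 side chain axial, so C9 reaches only the same face of the planar C10 radical and the fusion should be cis, with C10–CH3 cis to C5–H and to the C3 oxygen. C9 (chain equatorial, from the E olefin) and C8 (thermodynamic protonation) are transient and become sp2 in step 15. The step needs hydrogen-atom transfer to the 1,1-disubstituted alkene in preference to reduction of the enone, which the electron-rich alkene and the electron-poor trisubstituted enone should secure.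

Step 15
Reactants: 22 cis-fused ketone
Product: 24 bis(tert-butyldimethylsilyl) ether of 25, via trimethylsilyl enol ether 23 (not isolated)
Conditions: Me3SiI, (Me3Si)2NH, CH2Cl2, −20 to 25 °C; then Pd(OAc)2 (1.1 equiv), MeCN, 25 °C
Reagents that add atoms: none
Why: Thermodynamic silylation should give the more substituted C7=C8 silyl enol ether 23, and Saegusa–Ito oxidation (oxa-π-allyl palladium, β-hydride elimination of C9–H) installs the tetrasubstituted C8=C9 enone, removing the C8 and C9 stereocentres.

Step 16
Reactants: 24 bis-silyl ether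
Product: 25 target (CNP0290352.1)
Conditions: HF·pyridine, THF, 0 to 25 °C
Reagents that add atoms: none
Why: Fluoride-driven cleavage of both silyl ethers leaves the enone and all stereocentres untouched.

**Compound list**
1 | (+)-sclareolide | O=C1C[C@H]2[C@](C)(O1)CC[C@H]3C(C)(C)CCC[C@]23C | starting material
2 | 3β-hydroxysclareolide | O=C1C[C@H]2[C@](C)(O1)CC[C@H]3C(C)(C)[C@@H](O)CC[C@]23C | intermediate
3 | 3β-(tert-butyldimethylsilyloxy)sclareolide | O=C1C[C@H]2[C@](C)(O1)CC[C@H]3C(C)(C)[C@@H](O[Si](C)(C)C(C)(C)C)CC[C@]23C | intermediate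
4 | hydroxy Weinreb amide (3β-(tert-butyldimethylsilyloxy)-8α-hydroxy-N-methoxy-N-methyl-13,14,15,16-tetranorlabdan-12-amide) | CON(C)C(=O)C[C@H]1[C@](C)(O)CC[C@H]2C(C)(C)[C@@H](O[Si](C)(C)C(C)(C)C)CC[C@]12C | intermediate
5 | 3β-(tert-butyldimethylsilyloxy)-N-methoxy-N-methyl-13,14,15,16-tetranorlabd-8(17)-en-12-amide | CON(C)C(=O)C[C@H]1C(=C)CC[C@H]2C(C)(C)[C@@H](O[Si](C)(C)C(C)(C)C)CC[C@]12C | intermediate
6 | 3β-(tert-butyldimethylsilyloxy)-N-methoxy-N-methyl-8βH-13,14,15,16-tetranorlabdan-12-amide | CON(C)C(=O)C[C@H]1[C@H](C)CC[C@H]2C(C)(C)[C@@H](O[Si](C)(C)C(C)(C)C)CC[C@]12C | intermediate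
7 | 3β-(tert-butyldimethylsilyloxy)-8βH-13,14,15,16-tetranorlabdan-12-al | O=CC[C@H]1[C@H](C)CC[C@H]2C(C)(C)[C@@H](O[Si](C)(C)C(C)(C)C)CC[C@]12C | intermediate
8 | 3β-(tert-butyldimethylsilyloxy)-8βH-13,14,15,16-tetranorlabdan-12-ol | OCC[C@H]1[C@H](C)CC[C@H]2C(C)(C)[C@@H](O[Si](C)(C)C(C)(C)C)CC[C@]12C | intermediate
9 | 12-iodo-3β-(tert-butyldimethylsilyloxy)-8βH-13,14,15,16-tetranorlabdane | ICC[C@H]1[C@H](C)CC[C@H]2C(C)(C)[C@@H](O[Si](C)(C)C(C)(C)C)CC[C@]12C | intermediate
10 | (E)-3-iodo-2-methylprop-2-enoic acid | C/C(=C\I)C(=O)O | starting material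
11 | (E)-3-iodo-N-methoxy-N,2-dimethylprop-2-enamide | C/C(=C\I)C(=O)N(C)OC | intermediate
12 | alkylzinc iodide from 9 | I[Zn]CC[C@H]1[C@H](C)CC[C@H]2C(C)(C)[C@@H](O[Si](C)(C)C(C)(C)C)CC[C@]12C | intermediate
13 | Weinreb enamide of the trans-decalin half ((2E)-N-methoxy-N,2-dimethylpent-2-enamide, C4 = C12′, C5 = C11′) | CON(C)C(=O)/C(C)=C/CC[C@H]1[C@H](C)CC[C@H]2C(C)(C)[C@@H](O[Si](C)(C)C(C)(C)C)CC[C@]12C | intermediate
14 | neryl acetate | CC(C)=CCC/C(C)=C\COC(C)=O | starting material
15 | (S)-6,7-epoxyneryl acetate | CC1(C)O[C@H]1CC/C(C)=C\COC(C)=O | intermediate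
16 | [(1S,3S)-3-hydroxy-2,2-dimethyl-6-methylidenecyclohexyl]methyl acetate | C=C1CC[C@H](O)C(C)(C)[C@H]1COC(C)=O | intermediate
17 | [(1S,3S)-3-(tert-butyldimethylsilyloxy)-2,2-dimethyl-6-methylidenecyclohexyl]methyl acetate | C=C1CC[C@H](O[Si](C)(C)C(C)(C)C)C(C)(C)[C@H]1COC(C)=O | intermediate
18 | [(1S,3S)-3-(tert-butyldimethylsilyloxy)-2,2-dimethyl-6-methylidenecyclohexyl]methanol | C=C1CC[C@H](O[Si](C)(C)C(C)(C)C)C(C)(C)[C@H]1CO | intermediate
19 | iodide of 18 (ring-A iodide) | C=C1CC[C@H](O[Si](C)(C)C(C)(C)C)C(C)(C)[C@H]1CI | intermediate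
20 | alkyllithium from 19 | C=C1CC[C@H](O[Si](C)(C)C(C)(C)C)C(C)(C)[C@H]1C[Li] | intermediate
21 | dienone (ring-A CH2–C(=O)–C(CH3)=CH–CH2CH2–trans-decalin, E) | C=C1CC[C@H](O[Si](C)(C)C(C)(C)C)C(C)(C)[C@H]1CC(=O)/C(C)=C/CC[C@H]2[C@H](C)CC[C@H]3C(C)(C)[C@@H](O[Si](C)(C)C(C)(C)C)CC[C@]23C | intermediate
22 | bis-silylated cis-fused 8,9-dihydro ketone | C[C@@H]1[C@@H](CC[C@H]2[C@H](C)CC[C@H]3C(C)(C)[C@@H](O[Si](C)(C)C(C)(C)C)CC[C@]23C)[C@@]2(C)CC[C@H](O[Si](C)(C)C(C)(C)C)C(C)(C)[C@H]2CC1=O | intermediate
23 | C7 trimethylsilyl enol ether of 22 (C7=C8) | CC=1[C@@H](CC[C@H]2[C@H](C)CC[C@H]3C(C)(C)[C@@H](O[Si](C)(C)C(C)(C)C)CC[C@]23C)[C@@]2(C)CC[C@H](O[Si](C)(C)C(C)(C)C)C(C)(C)[C@H]2CC=1O[Si](C)(C)C | intermediate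
24 | bis(tert-butyldimethylsilyl) ether of 25 | CC1=C(CC[C@H]2[C@H](C)CC[C@H]3C(C)(C)[C@@H](O[Si](C)(C)C(C)(C)C)CC[C@]23C)[C@@]2(C)CC[C@H](O[Si](C)(C)C(C)(C)C)C(C)(C)[C@H]2CC1=O | intermediate
25 | target CNP0290352.1 | CC1=C(CC[C@H]2[C@H](C)CC[C@H]3C(C)(C)[C@@H](O)CC[C@]23C)[C@@]2(C)CC[C@H](O)C(C)(C)[C@H]2CC1=O | target

**Totals.** Total step count: 16. Longest linear sequence: 10 steps (steps 1, 2, 3, 4, 5, 6, 8, 14, 15, 16).

**Steps most likely to fail**

Step 14. The C10 radical may be reduced by the iron hydride before it cyclizes, or the enone may be reduced first, so that the open chain is merely hydrogenated. The fallback sets out from 19 and 13 and separates the two events. The alkyllithium addition is worked up with aqueous acid and dienone 21 is isolated. Markovnikov hydrobromination of the exocyclic alkene (Me3SiBr, MeOH, CH2Cl2, −40 °C) gives the tertiary C10 bromide of dienone 21 F1, drawn as one epimer because the configuration at C10 is immaterial. Slow addition of Bu3SnH with AIBN (benzene, 80 °C) generates the same C10 radical at low hydride concentration, and the 6-endo closure comes back to the route at 22.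

Step 10. With the Z olefin the chair that places the CH2OAc group axial may be eroded by a boat-like closure, which would lower the trans selectivity at C5. The fallback replaces starting material 14 by its commercial 2E isomer, geranyl acetate F2, and comes back to the route at 16. Shi epoxidation with the ordinary D-fructose-derived ketone gives (R)-6,7-epoxygeranyl acetate F3. The same Cp2TiCl cyclization, well behaved for E olefins, gives the cis hydroxy acetate [(1S,3R)-3-hydroxy-2,2-dimethyl-6-methylidenecyclohexyl]methyl acetate F4 with C5 already correct. Dess–Martin oxidation gives the ketone [(1S)-2,2-dimethyl-6-methylidene-3-oxocyclohexyl]methyl acetate F5. Reagent-controlled Corey–Bakshi–Shibata reduction ((R)-2-methyl-CBS-oxazaborolidine, catecholborane, toluene, −78 °C), with the quaternary C4 as the large group, should set the 3S alcohol without hydroborating the alkene, which gives 16.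

Step 15. Silylation may occur toward C6, or β-hydride elimination at the hindered C9–H may be slow, which would give the wrong enone or return the ketone. The fallback sets out from 22. Acid-mediated bromination with PhNMe3Br3 (THF, 0 °C) goes through the more substituted enol and gives the C8 bromo ketone of 22 F6. Dehydrobromination with Li2CO3 and LiBr (DMF, 120 °C) gives the conjugated tetrasubstituted enone and comes back at 24.

**Further compounds**
F1 | step 14 | tertiary C10 bromide of dienone 21 | C[C@@]1(Br)CC[C@H](O[Si](C)(C)C(C)(C)C)C(C)(C)[C@H]1CC(=O)/C(C)=C/CC[C@H]2[C@H](C)CC[C@H]3C(C)(C)[C@@H](O[Si](C)(C)C(C)(C)C)CC[C@]23C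
F2 | step 10 | geranyl acetate | CC(C)=CCC/C(C)=C/COC(C)=O
F3 | step 10 | (R)-6,7-epoxygeranyl acetate | CC1(C)O[C@@H]1CC/C(C)=C/COC(C)=O
F4 | step 10 | [(1S,3R)-3-hydroxy-2,2-dimethyl-6-methylidenecyclohexyl]methyl acetate | C=C1CC[C@@H](O)C(C)(C)[C@H]1COC(C)=O
F5 | step 10 | [(1S)-2,2-dimethyl-6-methylidene-3-oxocyclohexyl]methyl acetate | C=C1CCC(=O)C(C)(C)[C@H]1COC(C)=O
F6 | step 15 | C8 bromo ketone of 22 | C[C@]1(Br)[C@@H](CC[C@H]2[C@H](C)CC[C@H]3C(C)(C)[C@@H](O[Si](C)(C)C(C)(C)C)CC[C@]23C)[C@@]2(C)CC[C@H](O[Si](C)(C)C(C)(C)C)C(C)(C)[C@H]2CC1=O
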